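## Retrosynthetic overview

- **Feature:** in ring A, C4 and C10 flank C5, and each carries an axial methyl and an equatorial carbon (C18 on C4, C9 on C10). Ring A is therefore almost mirror-symmetric. Ring A of dehydroabietic acid, read with C4 and C10 exchanged, is the ent-configured C4/C5/C10 triad of the target with the oxygenated C18 equatorial.
- **Late disconnections:** the C15 malonate and C18 senecioate by acylation, C13 by Ru–BINAP hydrogenation of a (13E)-allylic alcohol, and C12–C13 by B-alkyl Suzuki coupling.
- **Ring B:** the C8–C9 bond comes from SmI2 ketyl–olefin closure of a C8 methyl ketone onto a C9=C11 enoate, which also sets C8 and C9.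
- **Keto enoate:** it comes from the ring A tricarboxyl fragment left after RuO4 removes the arene. The three carboxyl carbons are told apart by acid/ester state and by hindrance.
- **Ring order:** ring A is taken from the chiral pool and ring B is formed in the key step. No other ring is built.

Key step: step 12

Remark: labdane numbering of the target is used from the ring A diacid onward (former abietane C9 = C18, former C18 = C9, former C19 and C20 methyls = C20 and C19). (E)-3-Iodobut-2-en-1-ol is assumed to be a catalogue compound.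

## Route

Step 1
Reactants: 1 dehydroabietic acid
Product: 2 methyl dehydroabietate
Conditions: MeI, K2CO3, DMF, rt
Reagents that add atoms: iodomethane, CI
Why: Carboxylate O-alkylation (SN2 on MeI) avoids the hindered acyl carbon and marks this carboxyl, the future C9, as the only ester, with no stereocentre touched.

Step 2
Reactants: 2 methyl dehydroabietate
Product: 3 ring A C8/C18 diacid C9 methyl ester
Conditions: RuCl3·xH2O (5 mol %), NaIO4 (20 equiv), CCl4–MeCN–H2O 2:2:3, rt
Reagents that add atoms: sodium periodate, [Na+].[O-]I(=O)(=O)=O; water, O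
Why: RuO4 arene degradation (catalytic RuCl3 reoxidised by NaIO4) consumes the trialkylbenzene, the most electron-rich π system, and stops at the two carboxyl carbons that hang on sp3 carbons, so C4, C5 and C10 are carried over unchanged.

Step 3
Reactants: 3 ring A C8/C18 diacid C9 methyl ester
Product: 4 ring A C8 Weinreb amide C18 acid
Conditions: EDC·HCl (1.05 equiv), HOBt, MeNHOMe·HCl, N-methylmorpholine, CH2Cl2, 0 °C→rt
Reagents that add atoms: N,O-dimethylhydroxylamine hydrochloride, CNOC.Cl
Why: Carbodiimide amide coupling discriminates by hindrance, because only the primary-alkyl C8 carboxyl is open to the amine, and any activation of the tertiary C18 acid should drain through the seven-membered cyclic anhydride, which also opens at C8.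

Step 4
Reactants: 4 ring A C8 Weinreb amide C18 acid
Product: 5 ring A C8 methyl ketone C18 acid
Conditions: MeMgBr (3.2 equiv), THF, −20→0 °C; then 1 M HCl
Reagents that add atoms: methylmagnesium bromide, C[Mg]Br
Why: Weinreb ketone synthesis, in which the chelated tetrahedral adduct stops at the ketone (C17 installed) while the C18 acid is shielded as its magnesium carboxylate and the C9 ester by its quaternary neighbour.

Step 5
Reactants: 5 ring A C8 methyl ketone C18 acid
Product: 6 ring A C8 dioxolane C18 acid
Conditions: HOCH2CH2OH, p-TsOH (cat.), toluene, Dean–Stark reflux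
Reagents that add atoms: ethylene glycol, OCCO
Why: Acid-catalysed ketalisation masks the ketone for the two hydride steps, and the tertiary C18 acid does not esterify under Fischer-type conditions.

Step 6
Reactants: 6 ring A C8 dioxolane C18 acid
Product: 7 ring A C18 alcohol C9 methyl ester
Conditions: BH3·THF (2.5 equiv), THF, 0 °C→rt; then MeOH
Reagents that add atoms: none
Why: Chemoselective borane reduction proceeds through the acyloxyborane, works on tertiary acids as well, and is much faster than attack on the hindered methyl ester or the dioxolane.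

Step 7
Reactants: 7 ring A C18 alcohol C9 methyl ester
Product: 8 ring A C18 benzyl ether C9 methyl ester
Conditions: 2-benzyloxy-1-methylpyridinium triflate (2 equiv), MgO, PhCF3, 85 °C
Reagents that add atoms: 2-benzyloxy-1-methylpyridinium triflate, C[n+]1ccccc1OCc1ccccc1.[O-]S(=O)(=O)C(F)(F)F
Why: Neutral thermal benzyl transfer from the pyridinium salt etherifies the neopentyl alcohol without forming an alkoxide, which could otherwise close onto the C9 ester as a bridged lactone.

Step 8
Reactants: 8 ring A C18 benzyl ether C9 methyl ester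
Product: 9 ring A C9 alcohol
Conditions: LiAlH4, THF, 0 °C→reflux
Reagents that add atoms: none
Why: LiAlH4 ester reduction is the standard way to reduce hindered resin-acid esters, and the benzyl ether and dioxolane are inert to it.

Step 9
Reactants: 9 ring A C9 alcohol
Product: 10 ring A C9 aldehyde
Conditions: nPr4N[RuO4] (5 mol %), NMO, 4 Å MS, CH2Cl2, rt
Reagents that add atoms: none
Why: Ley–Griffith oxidation stops at the aldehyde under neutral conditions, and the quaternary α-carbon rules out epimerisation or enolisation.

Step 10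
Reactants: 10 ring A C9 aldehyde
Product: 11 ring A dioxolane (E)-enoate
Conditions: (EtO)2P(O)CH2CO2Et, NaH, THF, 0→50 °C
Reagents that add atoms: triethyl phosphonoacetate, CCOC(=O)CP(=O)(OCC)OCC
Why: Horner–Wadsworth–Emmons olefination of a non-enolisable α-quaternary aldehyde adds C11 and C12 and should give the (E)-enoate, since a bulky aldehyde substituent reinforces the normal E preference.

Step 11
Reactants: 11 ring A dioxolane (E)-enoate
Product: 12 ring A keto (E)-enoate
Conditions: 1 M HCl, THF, rt
Reagents that add atoms: water, O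
Why: Mild acid hydrolysis of the dioxolane frees the C8 ketone without base, so no enolate can add to the enoate.

Step 12
Reactants: 12 ring A keto (E)-enoate
Product: 13 ring B closed 8-hydroxy C12 ethyl ester
Conditions: SmI2 (2.5 equiv, 0.1 M in THF), HMPA (10 equiv), t-BuOH (2 equiv), THF, −78→0 °C, slow addition of 12
Reagents that add atoms: none
Why: Divalent samarium transfers one electron to the C8 ketone, the samarium-bound ketyl adds to C9 (the β-carbon of the C9=C11 enoate), and the C11 radical next to the ester takes a second electron to give a trivalent samarium enolate that t-BuOH protonates. The closest known reaction type is the SmI2 ketyl–olefin (reductive carbonyl–alkene) cyclisation of a ketone onto an α,β-unsaturated ester. Ring B closes 6-exo-trig, and because the C5–C6 and C10–C9 bonds are both equatorial on ring A the new ring can only be a trans-fused chair. C9 is set by the enoate arm lying equatorial in that chair, since an axial C11 would meet the axial hydrogens on C5 and C7. C8 is set by the HMPA-laden O–Sm group taking the equatorial site away from the axial C20 methyl, which leaves the small C17 methyl axial and places O and C11 trans. The step needs cyclisation to outrun simple reduction of the ketone or the enoate and needs β- rather than α-attack, and both are secured by the two adjacent equatorial arms on ring A, the quaternary C10 and the polarity match between the nucleophilic ketyl and the electron-poor β-carbon.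

Step 13
Reactants: 13 ring B closed 8-hydroxy C12 ethyl ester
Product: 14 8-O-TES C12 ethyl ester
Conditions: TESOTf, 2,6-lutidine, CH2Cl2, −78→0 °C
Reagents that add atoms: triethylsilyl triflate, CC[Si](CC)(CC)OS(=O)(=O)C(F)(F)F
Why: Silyl triflate silylation is strong enough for the hindered tertiary alcohol, and masking it before C12 is activated prevents closure to the 8,12-ether.

Step 14
Reactants: 14 8-O-TES C12 ethyl ester
Product: 15 8-O-TES C12 alcohol
Conditions: LiAlH4, Et2O, 0 °C
Reagents that add atoms: none
Why: LiAlH4 reduction of the unhindered ethyl ester is fast at 0 °C and leaves the tertiary silyl ether and the benzyl ether alone.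

Step 15
Reactants: 15 8-O-TES C12 alcohol
Product: 16 8-O-TES C12 iodide
Conditions: I2, PPh3, imidazole, CH2Cl2, 0 °C
Reagents that add atoms: iodine, II
Why: Appel-type iodination converts the only free, unhindered primary alcohol by SN2 under buffered conditions that the silyl ether tolerates.

Step 16
Reactants: 16 8-O-TES C12 iodide; 17 (E)-3-iodobut-2-en-1-ol
Product: 20 (13E)-allylic alcohol, via C12 alkyllithium 18 (not isolated), via lithium B-methoxy borate 19 (not isolated)
Conditions: t-BuLi (2.1 equiv), Et2O, −78 °C; 9-MeO-9-BBN, THF, −78 °C→rt; then 17, PdCl2(dppf) (5 mol %), AsPh3, 3 M aq K3PO4, DMF, rt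
Reagents that add atoms: none
Why: In this B-alkyl Suzuki–Miyaura coupling, iodine–lithium exchange and capture by the borinate give an ate complex that transmetalates directly, and oxidative addition of zerovalent palladium to the vinyl iodide and reductive elimination both retain the E geometry while the free hydroxyl is tolerated.

Step 17
Reactants: 20 (13E)-allylic alcohol
Product: 21 (13S)-C15 alcohol
Conditions: Ru(OAc)2[(R)-BINAP] (1 mol %), H2 (100 atm), MeOH–H2O 95:5, 20 °C
Reagents that add atoms: none
Why: In this Noyori-type asymmetric hydrogenation of an allylic alcohol the hydroxyl binds ruthenium, and as with (E)-configured geraniol-type substrates the (R)-BINAP complex should deliver H2 to the face that gives 13S, under catalyst control because the decalin stereocentres are remote, while benzyl and silyl ethers are inert.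

Step 18
Reactants: 22 Meldrum's acid; 23 2-(trimethylsilyl)ethanol
Product: 24 2-(trimethylsilyl)ethyl hydrogen malonate
Conditions: toluene, 100 °C
Reagents that add atoms: none
Why: Alcoholysis of Meldrum's acid opens the ring with loss of acetone and gives the malonic half ester directly.

Step 19
Reactants: 21 (13S)-C15 alcohol; 24 2-(trimethylsilyl)ethyl hydrogen malonate
Product: 25 C15 mixed malonate C18 benzyl ether
Conditions: DCC, DMAP (cat.), CH2Cl2, 0 °C→rt
Reagents that add atoms: none
Why: Steglich esterification acylates the only free hydroxyl, and the silylethyl ester keeps the second malonate carboxyl masked through hydrogenolysis and the second acylation.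

Step 20
Reactants: 25 C15 mixed malonate C18 benzyl ether
Product: 26 C15 mixed malonate C18 alcohol
Conditions: H2 (1 atm), Pd/C (10 %), EtOAc, rt
Reagents that add atoms: none
Why: Benzyl ether hydrogenolysis is placed after the C13 alkene has been saturated and before the senecioate is attached, so nothing else in the molecule is reducible.

Step 21
Reactants: 26 C15 mixed malonate C18 alcohol; 27 3-methylbut-2-enoic acid
Product: 28 C18 senecioate with 8-O-TES and silylethyl malonate
Conditions: DCC, DMAP, CH2Cl2, rt
Reagents that add atoms: none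
Why: Steglich esterification of the neopentyl primary alcohol avoids the acid chloride/amine pair, which could deconjugate the acyl group through a vinylketene, and C8–O is still silylated so only C18–OH can react.

Step 22
Reactants: 28 C18 senecioate with 8-O-TES and silylethyl malonate
Product: 29 target CNP0199440.1
Conditions: Bu4NF (5 equiv), THF, 0 °C→rt; then cold 0.5 M HCl to pH 3
Reagents that add atoms: none
Why: In this fluoride-induced desilylation, attack on silicon expels ethylene from the 2-(trimethylsilyl)ethyl ester and cleaves the tertiary TES ether in the same operation, the two alkyl esters are left alone, and brief cold acidification gives the free half malonate without touching the tertiary alcohol.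

## Compound list

1 | dehydroabietic acid (abieta-8,11,13-trien-18-oic acid, natural enantiomer) | CC(C)C1=CC2=C(C=C1)[C@]3(CCC[C@@]([C@@H]3CC2)(C)C(=O)O)C | starting material
2 | methyl dehydroabietate | CC(C)C1=CC2=C(C=C1)[C@]3(CCC[C@@]([C@@H]3CC2)(C)C(=O)OC)C | intermediate
3 | ring A C8/C18 diacid C9 methyl ester: 2-(2-carboxyethyl)-3-(methoxycarbonyl)-1,3-dimethylcyclohexane-1-carboxylic acid, the two methyls cis and axial, the three carbon arms equatorial | OC(=O)[C@@]1(C)CCC[C@](C(=O)OC)(C)[C@@H]1CCC(=O)O | intermediate
4 | ring A C8 Weinreb amide C18 acid (same ring A stereochemistry; C5 arm ends in CON(Me)OMe) | OC(=O)[C@@]1(C)CCC[C@](C(=O)OC)(C)[C@@H]1CCC(=O)N(C)OC | intermediate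
5 | ring A C8 methyl ketone C18 acid (C5 arm = 3-oxobutyl) | OC(=O)[C@@]1(C)CCC[C@](C(=O)OC)(C)[C@@H]1CCC(C)=O | intermediate
6 | ring A C8 dioxolane C18 acid (ketone as ethylene ketal) | OC(=O)[C@@]1(C)CCC[C@](C(=O)OC)(C)[C@@H]1CCC2(C)OCCO2 | intermediate
7 | ring A C18 alcohol C9 methyl ester (equatorial CH2OH on C4) | OC[C@@]1(C)CCC[C@](C(=O)OC)(C)[C@@H]1CCC2(C)OCCO2 | intermediate
8 | ring A C18 benzyl ether C9 methyl ester | c4ccccc4COC[C@@]1(C)CCC[C@](C(=O)OC)(C)[C@@H]1CCC2(C)OCCO2 | intermediate
9 | ring A C9 alcohol (equatorial CH2OH on C10) | c4ccccc4COC[C@@]1(C)CCC[C@](CO)(C)[C@@H]1CCC2(C)OCCO2 | intermediate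
10 | ring A C9 aldehyde (equatorial CHO on C10) | c4ccccc4COC[C@@]1(C)CCC[C@](C=O)(C)[C@@H]1CCC2(C)OCCO2 | intermediate
11 | ring A dioxolane (E)-enoate (ethyl (E)-acrylate arm on C10) | c4ccccc4COC[C@@]1(C)CCC[C@](/C=C/C(=O)OCC)(C)[C@@H]1CCC2(C)OCCO2 | intermediate
12 | ring A keto (E)-enoate, (4S,5S,10S): C4 axial Me and equatorial CH2OBn, C10 axial Me and equatorial (E)-CH=CHCO2Et, C5 equatorial 3-oxobutyl | c4ccccc4COC[C@@]1(C)CCC[C@](/C=C/C(=O)OCC)(C)[C@@H]1CCC(C)=O | intermediate
13 | ring B closed 8-hydroxy C12 ethyl ester, trans-decalin (4S,5S,8S,9S,10R): C17, C19 and C20 methyls axial on one face; C18, 8-OH and C11 equatorial | c4ccccc4COC[C@@]1(C)CCC[C@]2(C)[C@@H]1CC[C@](C)(O)[C@H]2CC(=O)OCC | intermediate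
14 | 8-O-TES C12 ethyl ester (core as in 13) | c4ccccc4COC[C@@]1(C)CCC[C@]2(C)[C@@H]1CC[C@](C)(O[Si](CC)(CC)CC)[C@H]2CC(=O)OCC | intermediate
15 | 8-O-TES C12 alcohol | c4ccccc4COC[C@@]1(C)CCC[C@]2(C)[C@@H]1CC[C@](C)(O[Si](CC)(CC)CC)[C@H]2CCO | intermediate
16 | 8-O-TES C12 iodide | c4ccccc4COC[C@@]1(C)CCC[C@]2(C)[C@@H]1CC[C@](C)(O[Si](CC)(CC)CC)[C@H]2CCI | intermediate
17 | (E)-3-iodobut-2-en-1-ol | I/C(C)=C/CO | starting material
18 | C12 alkyllithium | c4ccccc4COC[C@@]1(C)CCC[C@]2(C)[C@@H]1CC[C@](C)(O[Si](CC)(CC)CC)[C@H]2CC[Li] | intermediate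
19 | lithium B-methoxy borate (B-alkyl-B-methoxy-9-BBN ate complex, boron on C12) | [Li+].c4ccccc4COC[C@@]1(C)CCC[C@]2(C)[C@@H]1CC[C@](C)(O[Si](CC)(CC)CC)[C@H]2CC[B-]3(OC)C5CCCC3CCC5 | intermediate
20 | (13E)-allylic alcohol (18-benzyloxy-8-triethylsilyloxy-labd-13-en-15-ol of the ent series, core as in 13) | c4ccccc4COC[C@@]1(C)CCC[C@]2(C)[C@@H]1CC[C@](C)(O[Si](CC)(CC)CC)[C@H]2CC/C(C)=C/CO | intermediate
21 | (13S)-C15 alcohol | c4ccccc4COC[C@@]1(C)CCC[C@]2(C)[C@@H]1CC[C@](C)(O[Si](CC)(CC)CC)[C@H]2CC[C@H](C)CCO | intermediate
22 | Meldrum's acid (2,2-dimethyl-1,3-dioxane-4,6-dione) | CC1(C)OC(=O)CC(=O)O1 | starting material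
23 | 2-(trimethylsilyl)ethanol | C[Si](C)(C)CCO | starting material
24 | 2-(trimethylsilyl)ethyl hydrogen malonate | C[Si](C)(C)CCOC(=O)CC(=O)O | intermediate
25 | C15 mixed malonate C18 benzyl ether | c4ccccc4COC[C@@]1(C)CCC[C@]2(C)[C@@H]1CC[C@](C)(O[Si](CC)(CC)CC)[C@H]2CC[C@H](C)CCOC(=O)CC(=O)OCC[Si](C)(C)C | intermediate
26 | C15 mixed malonate C18 alcohol | OC[C@@]1(C)CCC[C@]2(C)[C@@H]1CC[C@](C)(O[Si](CC)(CC)CC)[C@H]2CC[C@H](C)CCOC(=O)CC(=O)OCC[Si](C)(C)C | intermediate
27 | 3-methylbut-2-enoic acid (senecioic acid) | CC(C)=CC(=O)O | starting material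
28 | C18 senecioate with 8-O-TES and silylethyl malonate | CC(C)=CC(=O)OC[C@@]1(C)CCC[C@]2(C)[C@@H]1CC[C@](C)(O[Si](CC)(CC)CC)[C@H]2CC[C@H](C)CCOC(=O)CC(=O)OCC[Si](C)(C)C | intermediate
29 | target CNP0199440.1, (4S,5S,8S,9S,10R,13S): 8-hydroxy-18-(3-methylbut-2-enoyloxy)labdan-15-yl hydrogen malonate of the ent series | CC(C)=CC(=O)OC[C@@]1(C)CCC[C@]2(C)[C@@H]1CC[C@](C)(O)[C@H]2CC[C@H](C)CCOC(=O)CC(=O)O | target

## Step count and main risks

Total step count: 22. Longest linear sequence: 21 (steps 1–17 and 19–22).

**Step 12.**
- What may go wrong: the ketyl has to attack a carbon next to the quaternary C10. Simple reduction of the ketone or the enoate may therefore outrun ring closure.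
- The syn-axial contact of the C17 and C20 methyls may erode facial selectivity at C8.
- The samarium alkoxide may also lactonise onto the ester, which would block step 13.
- Fallback: it sets out from 11 and comes back at 20. It closes the same C8–C9 bond with reversed polarity at C9.
- iBu2AlH (CH2Cl2, −78 °C) reduces the enoate to the dioxolane allylic alcohol F1.
- 1 M HCl in THF frees the ketone to give the keto allylic alcohol F2.
- CBr4/PPh3 gives the keto allylic bromide F3.
- CrCl2 in THF converts the bromide into an (E)-allylchromium species, which adds through its γ-carbon C9 to the C8 ketone in an intramolecular Nozaki–Hiyama allylation. This should give the 8-hydroxy-9-vinyl decalin F4.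
- The closed Zimmerman–Traxler chair is trans-fused to the forming ring B, so oxygen and vinyl both end up equatorial.
- TESOTf/2,6-lutidine gives the 8-O-TES 9-vinyl decalin F5, and 9-BBN-H adds to the vinyl group to give the C12 B-alkyl-9-BBN F6.
- F6 couples with 17 under PdCl2(dppf)/aq K3PO4 to give 20.

**Step 2.**
- What may go wrong: oxidation of the benzylic CH2 (the future C7) may compete with attack on the ring. Subsequent cleavage would then shorten the C5 arm by one carbon. Incomplete degradation of the ring is also possible.
- Fallback: it sets out from 2 and comes back at 3. The arene is first made much more electron-rich and is then cleaved with ozone.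
- Friedel–Crafts acetylation (AcCl, AlCl3, CH2Cl2) gives methyl 12-acetyldehydroabietate F7.
- Baeyer–Villiger oxidation (mCPBA, CF3CO2H cat., CH2Cl2) gives methyl 12-acetoxydehydroabietate F8.
- K2CO3 in MeOH gives methyl 12-hydroxydehydroabietate F9.
- Exhaustive ozonolysis of the phenol (O3, CH2Cl2–MeOH, −78 °C; then H2O2, HCO2H) should give 3 without benzylic oxidation.

**Step 16.**
- What may go wrong: iodine–lithium exchange may be incomplete.
- The C12 carbanion may be protonated, or silicon may migrate to it, before boron capture.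
- The alkylpalladium species may undergo β-hydride elimination.
- Fallback: it sets out from 16 and comes back at 20. It builds the trisubstituted alkene by carbonyl olefination instead of cross-coupling.
- Alkylation of 2-lithio-2-methyl-1,3-dithiane (n-BuLi, THF, DMPU, −30 °C) with 16 gives the C13 dithiane F10.
- MeI/CaCO3 in aqueous MeCN gives the C13 methyl ketone F11.
- Horner–Wadsworth–Emmons olefination (triethyl phosphonoacetate, NaH, THF) gives the (13E)-C15 ethyl enoate F12, after chromatographic removal of the Z isomer.
- iBu2AlH (CH2Cl2, −78 °C) then gives 20.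

## Further compounds

F1 | step 12 | dioxolane allylic alcohol | c4ccccc4COC[C@@]1(C)CCC[C@](/C=C/CO)(C)[C@@H]1CCC2(C)OCCO2
F2 | step 12 | keto allylic alcohol | c4ccccc4COC[C@@]1(C)CCC[C@](/C=C/CO)(C)[C@@H]1CCC(C)=O
F3 | step 12 | keto allylic bromide | c4ccccc4COC[C@@]1(C)CCC[C@](/C=C/CBr)(C)[C@@H]1CCC(C)=O
F4 | step 12 | 8-hydroxy-9-vinyl decalin | c4ccccc4COC[C@@]1(C)CCC[C@]2(C)[C@@H]1CC[C@](C)(O)[C@H]2C=C
F5 | step 12 | 8-O-TES 9-vinyl decalin | c4ccccc4COC[C@@]1(C)CCC[C@]2(C)[C@@H]1CC[C@](C)(O[Si](CC)(CC)CC)[C@H]2C=C
F6 | step 12 | C12 B-alkyl-9-BBN | c4ccccc4COC[C@@]1(C)CCC[C@]2(C)[C@@H]1CC[C@](C)(O[Si](CC)(CC)CC)[C@H]2CCB3C5CCCC3CCC5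
F7 | step 2 | methyl 12-acetyldehydroabietate | CC(C)C1=CC2=C(C=C1C(C)=O)[C@]3(CCC[C@@]([C@@H]3CC2)(C)C(=O)OC)C
F8 | step 2 | methyl 12-acetoxydehydroabietate | CC(C)C1=CC2=C(C=C1OC(C)=O)[C@]3(CCC[C@@]([C@@H]3CC2)(C)C(=O)OC)C
F9 | step 2 | methyl 12-hydroxydehydroabietate | CC(C)C1=CC2=C(C=C1O)[C@]3(CCC[C@@]([C@@H]3CC2)(C)C(=O)OC)C
F10 | step 16 | C13 dithiane | c4ccccc4COC[C@@]1(C)CCC[C@]2(C)[C@@H]1CC[C@](C)(O[Si](CC)(CC)CC)[C@H]2CCC3(C)SCCCS3
F11 | step 16 | C13 methyl ketone | c4ccccc4COC[C@@]1(C)CCC[C@]2(C)[C@@H]1CC[C@](C)(O[Si](CC)(CC)CC)[C@H]2CCC(C)=O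
F12 | step 16 | (13E)-C15 ethyl enoate | c4ccccc4COC[C@@]1(C)CCC[C@]2(C)[C@@H]1CC[C@](C)(O[Si](CC)(CC)CC)[C@H]2CC/C(C)=C/C(=O)OCC
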